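Read the plateau of each earlier run rather than its rise, and price the incoming ligand by that plateau.

Minutes of the meeting on flasks beta, zeta and delta, which differ in their charge of incoming ligand.

| flask | starting complex | incoming ligand | remark | time |
|---|---|---|---|---|
| red | 48 mM | 27 mM | run made earlier |  |
| green | 48 mM | 48 mM | run made earlier |  |
| grey | 48 mM | 87 mM | run made earlier |  |
| beta | 48 mM | 24.0 mM |  | 10 d |
| zeta | 48 mM | 72.0 mM |  | 10 d |
| delta | 48 mM | 96.0 mM |  | 10 d |

| run | time / d | complex with two exchanged / % |
|---|---|---|
| red | 0.417 | 1 |
| red | 1.25 | 4 |
| red | 2.50 | 2 |
| red | 4.00 | 4 |
| red | 5.00 | 3 |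
| green | 0.417 | 4 |
| green | 1.25 | 10 |
| green | 2.50 | 10 |
| green | 4.00 | 10 |
| green | 5.00 | 9 |
| grey | 0.417 | 11 |
| grey | 0.833 | 18 |
| grey | 1.25 | 21 |
| grey | 2.50 | 20 |
| grey | 5.00 | 23 |

(readings scatter by 1.5 percentage points)

- steps thought possible: starting complex + incoming ligand -> leaving ligand + complex with one exchanged; complex with one exchanged -> side product; complex with one exchanged + incoming ligand -> leaving ligand + complex with two exchanged; complex with two exchanged <-> isomer of the product; complex with two exchanged + incoming ligand <-> leaving ligand + complex with three exchanged

- final complex with two exchanged, as a percentage of the starting complex charged, for each flask in turn (beta, zeta, delta)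

The analyst reported that complex with two exchanged stops climbing early: green read 10% after 1.25 d and 9% after 5.00 d, and grey read 21% after 1.25 d and 23% after 5.00 d, steps of the order of the scatter of 1.5 percentage points. The kineticist wanted every step of the scheme fitted. The analyst answered that readings of a single species were thin ground for that, and proposed freezing each run at its plateau mean, 9.75% for green and 21.3% for grey.

From these the analyst drew one number, the plateau gain, a differential yield: the mM of complex with two exchanged gained at the plateau per extra mM of incoming ligand charged, here 0.143.

The kineticist demanded a test on the run not used. At the red charge the frozen line gives 3.51%, and the red plateau reads 3.25%. The meeting accepted the line and reckoned 2.62% for beta, 16.9% for zeta and 24.0% for delta, the kineticist noting that delta lies beyond grey.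

The forecast gave 2.5%, 17% and 24.5%, calling its delta value “the least certain value”.

The simulation gives 2.84% for beta, 17.4% for zeta and 22.4% for delta.

    starting complex + incoming ligand → leaving ligand + complex with one exchanged (k = 0.990 M⁻¹ h⁻¹)
    complex with one exchanged → side product (k = 0.117 h⁻¹)
    complex with one exchanged + incoming ligand → leaving ligand + complex with two exchanged (k = 1.31 M⁻¹ h⁻¹)
    complex with two exchanged ⇌ isomer of the product (K = 0.425, k = 0.0235 h⁻¹)
    complex with two exchanged + incoming ligand ⇌ leaving ligand + complex with three exchanged (K = 0.600, k = 0.205 M⁻¹ h⁻¹)

From the green plateau reading to zeta the plateau gain comes out at 0.153, against the frozen 0.143, but from zeta to delta it is 0.100, which is less. The zeta yield is held down in part by the loss of complex with one exchanged to side product. Zeta run without that step reaches 44.6% instead of 17.4%, which recovers 33% of what zeta lacks of the full charge of starting complex.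

The earlier runs and the new flask are calculated from invented constants.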